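(Its constants stand for no real mixture; no experiment stands behind them.)

At the reading, 5.0 min after the start, what stands in the flask depends on how the dissolved substrate was shared between two steps, so I reckoned with rates.

solid substrate 0.50 mM; reagent 1.00 equiv; time 5.0 min

    solid substrate ⇌ dissolved substrate, rate k1*(cs1 - [dissolved substrate]) while solid is left; crystals form when [dissolved substrate] > cs1 (cs1 = 0.17 mM, k1 = 0.412 /s)
    dissolved substrate + reagent → target (k2 = 95.0 /M/s)
    2 dissolved substrate → side product (k3 = 181 /M/s)
    crystals ⇌ target, rate k4*(cs4 - [target]) while solid is left; crystals form when [target] > cs4 (cs4 = 0.40 mM, k4 = 0.354 /s)
    target ⇌ isomer of the product (K5 = 1.33, k5 = 0.0101 /s)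

* target and crystals together at 5.0 min, in percent of the solid substrate charged
* the change that raises the amount of target and crystals together at 5.0 min, in percent of the solid substrate charged most ("none" if none brings more than 2 percentage points) (gamma / alpha / delta / beta / none)
* amount of target and crystals together at 5.0 min, in percent of the solid substrate charged, after gamma

- gamma: doubling the dissolution coefficient of step 1, all else as stated
- alpha: doubling the solubility in step 1, all else as stated
- delta: doubling the amount of reagent, all else as stated
- beta: doubling the solubility in step 4, all else as stated

Reagent and solid substrate are charged equally, and the side step takes no reagent. So the reagent used equals target, crystals and isomer of the product together, and once no substrate stands solid or dissolved, the reagent left, in percent of its charge, equals the side product.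

With the solution at solubility and reagent as charged, the target step would use 0.00808 mM/s and the side step 0.0105 mM/s, a ratio of 0.772. Together they use less than the 0.0700 mM/s the solid delivers into empty solution.

Two things slow these rates. For the solid to deliver only what is used, c(dissolved substrate) must stand lower, by a factor I took as 0.735. That slows the target step once and the side step twice over. Reagent being used slows the target step further, by about 0.782 on average.

So I carried the split 0.821, the target step's rate over the side step's use, with both slowings in it; it is a selectivity factor. It sends 45.1 % to target. That stays below the solubility of step 4, 0.225 mM against 0.40 mM, so I expected no crystals. Relaxation is short against the time, 0.653 min against 5.0 min, so target keeps 42.9 % of that, giving 19.4 %. Gamma, the doubling of k1, brings the factor to 0.868 and gives 17.6 %. Reagent is a direct factor in the split, so I chose delta.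

The forecast gave 23 %, delta and 22 %, reasoning that “Doubling the reagent favours the productive step over dimerisation”.

The simulation gave 21.1 %, delta with a gain of 8.3 percentage points, and 20.4 %.

In this flask, at 0.182 min, the target step ran at 0.84 of the side step's use, but that is one moment; over the whole run, reagent used over side product came to 0.930, and that is the figure to set beside my split of 0.821. The flask ended with 52 % of its reagent and 51.6 % as side product. In the neighbour with 1.2 mM of solid substrate, and as much reagent, the ratio becomes 1.85, with factors 0.574 and 0.675, so the split is 2.18 and the yield 29.4 %. The simulation gave that neighbour 27.8 %.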